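The benzotropolone is numbered C1–C4 (benzo ring), C4a, C5–C9 (seven-membered ring), C9a. The route rests on cutting the C7–C8 bond of the seven-membered ring. C5/C6 are carried as a 1,2-diketone, already at tropolone oxidation level, whose only enolisable carbon is C7, the one bearing chroman B. In one operation a Lewis acid turns the C9a arylacetaldehyde dimethyl acetal into an oxocarbenium ion (C8) that is trapped by the C6 trimethylsilyl enol ether, closing the seven-membered ring. The precursor is a pentasubstituted benzene with galloylated flavan A at C1, the acetal chain at C9a and the silyloxy enone carrying chroman B at C4a.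

Key step: step 18

Remark: "flavan A" is the galloylated flavan on C1 and "chroman B" the chroman on C7; compound 23 is carried as a mixture at C7/C8 because both carbons become sp2 in step 19, and compounds 4, 8 and 15 are taken as purchasable.

Step 1
Reactants: 1 acrolein
Product: 2 rac-hex-1-en-5-yn-3-ol
Conditions: propargyl bromide, Zn dust, THF, 0 °C; H2O work-up
Reagents that add atoms: propargyl bromide, C#CCBr
Why: Barbier-type zinc propargylation adds 1,2 to the enal and should give mainly the homopropargylic carbinol; the racemate is resolved in step 2.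

Step 2
Reactants: 2 rac-hex-1-en-5-yn-3-ol
Product: 3 (2R,3S)-1,2-epoxyhex-5-yn-3-ol, that is (1S)-1-[(2R)-oxiran-2-yl]but-3-yn-1-ol
Conditions: Ti(OiPr)4, L-(+)-DIPT, t-BuOOH (0.45 equiv), 4 Å MS, CH2Cl2, −20 °C
Reagents that add atoms: tert-butyl hydroperoxide, CC(C)(C)OO
Why: Sharpless kinetic resolution of a secondary allylic alcohol: with L-(+)-DIPT only the (S)-alcohol should be epoxidised, on the face that makes the oxirane carbon R and erythro to the carbinol (both stereocentres of chroman B originate here), while the (R)-alcohol is left and separated.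

Step 3
Reactants: 3 (2R,3S)-1,2-epoxyhex-5-yn-3-ol; 4 3,5-bis(benzyloxy)phenol
Product: 5 1,3-bis(benzyloxy)-5-{[(1R)-1-[(2R)-oxiran-2-yl]but-3-yn-1-yl]oxy}benzene
Conditions: PPh3, DIAD, THF, 0 °C → rt
Reagents that add atoms: none
Why: Mitsunobu etherification: SN2 attack of the phenoxide on the alkoxyphosphonium ion inverts the carbinol (S → R), which becomes C2 of chroman B, and the neutral conditions leave the epoxide intact.

Step 4
Reactants: 5 1,3-bis(benzyloxy)-5-{[(1R)-1-[(2R)-oxiran-2-yl]but-3-yn-1-yl]oxy}benzene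
Product: 6 (2R,3R)-5,7-bis(benzyloxy)-2-(prop-2-yn-1-yl)chroman-3-ol (2,3-cis)
Conditions: BF3·OEt2 (0.3 equiv), CH2Cl2, −78 → −30 °C
Reagents that add atoms: none
Why: Intramolecular Friedel–Crafts epoxide–arene cyclisation: the ortho carbon of the phloroglucinol-type ring attacks the terminal epoxide carbon (six-membered ring favoured over the five-membered alternative), both existing stereocentres are spectators so the 2,3-cis chromanol should result, and BF3 does not activate the alkyne.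

Step 5
Reactants: 6 (2R,3R)-5,7-bis(benzyloxy)-2-(prop-2-yn-1-yl)chroman-3-ol
Product: 7 (2R,3R)-3,5,7-tris(benzyloxy)-2-(prop-2-yn-1-yl)chromane (chroman B alkyne)
Conditions: NaH, BnBr, Bu4NI (cat.), DMF, 0 °C → rt
Reagents that add atoms: benzyl bromide, BrCc1ccccc1
Why: Williamson etherification of the secondary alkoxide; the benzyl ether keeps the 3-oxygen from adding to the later diketone and leaves with all other benzyl groups in step 20.

Step 6
Reactants: 8 3-bromo-4,5-dihydroxybenzaldehyde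
Product: 9 3,4-bis(benzyloxy)-5-bromobenzaldehyde
Conditions: BnBr, K2CO3, DMF, 50 °C
Reagents that add atoms: benzyl bromide, BrCc1ccccc1
Why: Williamson O-benzylation of both catechol hydroxyls under standard carbonate conditions.

Step 7
Reactants: 9 3,4-bis(benzyloxy)-5-bromobenzaldehyde
Product: 10 4,5-bis(benzyloxy)-3-bromo-2-iodobenzaldehyde
Conditions: I2, CF3CO2Ag, CH2Cl2, rt, dark
Reagents that add atoms: iodine, [I][I]
Why: Silver-assisted electrophilic aromatic iodination is expected para to the 3-benzyloxy group, the position between the formyl group and bromine, as para direction by an ether oxygen dominates in 3,4-dialkoxybenzaldehydes.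

Step 8
Reactants: 10 4,5-bis(benzyloxy)-3-bromo-2-iodobenzaldehyde
Product: 11 rac-1-[4,5-bis(benzyloxy)-3-bromo-2-iodophenyl]prop-2-en-1-ol
Conditions: vinylmagnesium bromide, THF, −78 °C; H2O work-up
Reagents that add atoms: vinylmagnesium bromide, C=C[Mg]Br
Why: Grignard 1,2-addition to the aldehyde at −78 °C, where halogen–magnesium exchange at the aryl iodide should not compete; the racemate is resolved in step 9.

Step 9
Reactants: 11 rac-1-[4,5-bis(benzyloxy)-3-bromo-2-iodophenyl]prop-2-en-1-ol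
Product: 12 (S)-[4,5-bis(benzyloxy)-3-bromo-2-iodophenyl][(2R)-oxiran-2-yl]methanol
Conditions: Ti(OiPr)4, L-(+)-DIPT, t-BuOOH (0.45 equiv), 4 Å MS, CH2Cl2, −20 °C
Reagents that add atoms: tert-butyl hydroperoxide, CC(C)(C)OO
Why: Sharpless kinetic resolution as in step 2: L-(+)-DIPT should epoxidise only the (R)-enantiomer of 11 (the same spatial series as in step 2, the descriptor changing because aryl outranks vinyl) to the erythro epoxy alcohol, which sets both stereocentres of flavan A.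

Step 10
Reactants: 12 (S)-[4,5-bis(benzyloxy)-3-bromo-2-iodophenyl][(2R)-oxiran-2-yl]methanol; 4 3,5-bis(benzyloxy)phenol
Product: 13 1,3-bis(benzyloxy)-5-{(R)-[4,5-bis(benzyloxy)-3-bromo-2-iodophenyl][(2R)-oxiran-2-yl]methoxy}benzene
Conditions: PPh3, DIAD, toluene, 0 °C → rt
Reagents that add atoms: none
Why: Mitsunobu etherification with inversion at the benzylic carbinol (S → R, the future C2 of flavan A); the two halogens and the twisted 4-benzyloxy group disfavour benzylic ionisation, so the substitution should stay SN2.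

Step 11
Reactants: 13 1,3-bis(benzyloxy)-5-{(R)-[4,5-bis(benzyloxy)-3-bromo-2-iodophenyl][(2R)-oxiran-2-yl]methoxy}benzene
Product: 14 (2R,3R)-5,7-bis(benzyloxy)-2-[4,5-bis(benzyloxy)-3-bromo-2-iodophenyl]chroman-3-ol (2,3-cis)
Conditions: AuCl3 (5 mol%), AgOTf (15 mol%), CH2Cl2, rt
Reagents that add atoms: none
Why: Gold-catalysed intramolecular epoxide–arene (Friedel–Crafts) cyclisation, the ring closure of step 4 under the milder trivalent-gold conditions known for 2-aryl chroman-3-ols because the benzylic aryl ether would not stand a strong Lewis acid; C2 and C3 are untouched, so the cis flavan-3-ol should form.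

Step 12
Reactants: 14 (2R,3R)-5,7-bis(benzyloxy)-2-[4,5-bis(benzyloxy)-3-bromo-2-iodophenyl]chroman-3-ol; 15 3,4,5-tris(benzyloxy)benzoic acid
Product: 16 (2R,3R)-5,7-bis(benzyloxy)-2-[4,5-bis(benzyloxy)-3-bromo-2-iodophenyl]chroman-3-yl 3,4,5-tris(benzyloxy)benzoate
Conditions: DCC, DMAP, CH2Cl2, rt
Reagents that add atoms: none
Why: Steglich esterification, the standard way to galloylate the axial 3-hydroxyl of cis flavan-3-ols, with no change at C3.

Step 13
Reactants: 16 (2R,3R)-5,7-bis(benzyloxy)-2-[4,5-bis(benzyloxy)-3-bromo-2-iodophenyl]chroman-3-yl 3,4,5-tris(benzyloxy)benzoate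
Product: 17 (2R,3R)-5,7-bis(benzyloxy)-2-{4,5-bis(benzyloxy)-3-bromo-2-[(E)-2-ethoxyethenyl]phenyl}chroman-3-yl 3,4,5-tris(benzyloxy)benzoate
Conditions: (E)-2-(2-ethoxyvinyl)-4,4,5,5-tetramethyl-1,3,2-dioxaborolane, Pd(dppf)Cl2 (5 mol%), K3PO4, dioxane/H2O 9:1, 60 °C
Reagents that add atoms: (E)-2-(2-ethoxyvinyl)-4,4,5,5-tetramethyl-1,3,2-dioxaborolane, CCO/C=C/B1OC(C)(C)C(C)(C)O1
Why: Suzuki–Miyaura coupling in which zerovalent palladium inserts into the C–I bond much faster than into the neighbouring C–Br bond, so only the iodide should be exchanged for the masked acetaldehyde unit.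

Step 14
Reactants: 17 (2R,3R)-5,7-bis(benzyloxy)-2-{4,5-bis(benzyloxy)-3-bromo-2-[(E)-2-ethoxyethenyl]phenyl}chroman-3-yl 3,4,5-tris(benzyloxy)benzoate
Product: 19 (2R,3R)-5,7-bis(benzyloxy)-2-[4,5-bis(benzyloxy)-3-bromo-2-(2,2-dimethoxyethyl)phenyl]chroman-3-yl 3,4,5-tris(benzyloxy)benzoate, via mixed ethyl methyl acetal 18 (not isolated)
Conditions: MeOH (excess), PPTS (cat.), CH2Cl2, rt
Reagents that add atoms: methanol, CO
Why: Acid-catalysed addition of methanol to the enol ether and transacetalisation in excess methanol should give the dimethyl acetal; it is made only now because the Lewis-acid steps 4 and 11 would not tolerate it.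

Step 15
Reactants: 19 (2R,3R)-5,7-bis(benzyloxy)-2-[4,5-bis(benzyloxy)-3-bromo-2-(2,2-dimethoxyethyl)phenyl]chroman-3-yl 3,4,5-tris(benzyloxy)benzoate; 7 (2R,3R)-3,5,7-tris(benzyloxy)-2-(prop-2-yn-1-yl)chromane
Product: 20 (2R,3R)-5,7-bis(benzyloxy)-2-{4,5-bis(benzyloxy)-2-(2,2-dimethoxyethyl)-3-[3-((2R,3R)-3,5,7-tris(benzyloxy)chroman-2-yl)prop-1-yn-1-yl]phenyl}chroman-3-yl 3,4,5-tris(benzyloxy)benzoate
Conditions: Pd(PhCN)2Cl2 (5 mol%), [HP(t-Bu)3]BF4 (10 mol%), CuI (5 mol%), i-Pr2NH, dioxane, rt → 45 °C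
Reagents that add atoms: none
Why: Sonogashira coupling with a tri-tert-butylphosphine-ligated zerovalent palladium catalyst, which inserts into hindered electron-rich aryl bromides near room temperature, while the mild amine base spares the ester and the acetal.

Step 16
Reactants: 20 (the diarylalkyne of step 15)
Product: 21 1-aryl-3-[(2R,3R)-3,5,7-tris(benzyloxy)chroman-2-yl]propane-1,2-dione, aryl = 2,3-bis(benzyloxy)-6-(2,2-dimethoxyethyl)-5-[flavan A gallate]phenyl
Conditions: KMnO4, NaHCO3, MgSO4, acetone/CH2Cl2/H2O, 0 °C → rt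
Reagents that add atoms: potassium permanganate, [K+].[O-][Mn](=O)(=O)=O
Why: Buffered permanganate oxidation of a disubstituted alkyne to the 1,2-diketone, chosen over PdCl2/DMSO because it is neutral and brings no π-acid that could drive the neighbouring acetal oxygen onto the alkyne.

Step 17
Reactants: 21 (the 1,2-diketone acetal of step 16)
Product: 22 (Z)-1-aryl-3-[(2R,3R)-3,5,7-tris(benzyloxy)chroman-2-yl]-2-(trimethylsilyloxy)prop-2-en-1-one, aryl as in 21 (acetal enol silane)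
Conditions: Et3N (3 equiv), TMSOTf (1.3 equiv), CH2Cl2, −78 °C; cold NaHCO3, used crude
Reagents that add atoms: trimethylsilyl trifluoromethanesulfonate, C[Si](C)(C)OS(=O)(=O)C(F)(F)F
Why: Soft enolisation (O-silylation at C6, then deprotonation at C7, the only α-hydrogens) should give the Z 2-silyloxy enone without a free enolate, so the chroman B ring oxygen β to C7 is not expelled, and the low temperature with excess amine keeps the silyl triflate from ionising the acetal.

Step 18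
Reactants: 22 (the acetal enol silane of step 17)
Product: 23 1-[flavan A gallate]-3,4-bis(benzyloxy)-8-methoxy-7-[(2R,3R)-3,5,7-tris(benzyloxy)chroman-2-yl]-8,9-dihydro-5H-benzo[7]annulene-5,6(7H)-dione (C7/C8 mixture)
Conditions: TMSOTf (0.2 equiv), 2,6-di-tert-butyl-4-methylpyridine, CH2Cl2, −78 °C; Et3N quench
Reagents that add atoms: none
Why: TMSOTf silylates one acetal methoxy group and expels Me3SiOMe, the oxocarbenium ion at C8 is attacked by C7 of the enol silane, and loss of the silyl group from the C6 oxygen returns the promoter. This is an intramolecular Mukaiyama-type addition of an enol silane to an acetal, in which pyruvate-type 2-silyloxy enones are established nucleophiles. The seven-membered ring closes in the 7-(enolendo)-exo-trig mode. The new centres C7 and C8 are not controlled (chroman B gives only a weak substrate bias) and need not be, since both become sp2 in step 19. The site selectivity that is needed is built in: C7 is the only enol carbon because C5 is flanked by the arene, and the acetal is the only latent electrophile. Low temperature, substoichiometric promoter and a hindered pyridine base are chosen so that C–C closure outruns capture of the cation by the C5 carbonyl oxygen (the way to a 2-benzopyrylium salt) and proton loss to the enol ether.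

Step 19
Reactants: 23 (the 8-methoxy dione of step 18)
Product: 25 perbenzylated benzotropolone 1-[flavan A gallate]-3,4-bis(benzyloxy)-6-hydroxy-7-[(2R,3R)-3,5,7-tris(benzyloxy)chroman-2-yl]-5H-benzo[7]annulen-5-one, via 7-ene-5,6-dione 24 (not isolated)
Conditions: CSA (0.2 equiv), toluene, 40 °C
Reagents that add atoms: none
Why: Acid-catalysed β-elimination of methanol through the C6 enol, then dienolisation through C9 to the aromatic tropolone, with no redox step; acid replaces base because a C7 enolate made with an amidine base would expel the chroman B aryloxide (the better leaving group) before methoxide and scramble its C2.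

Step 20
Reactants: 25 (the perbenzylated benzotropolone of step 19)
Product: 26 CNP0217128.1
Conditions: H2 (1 atm), Pd(OH)2/C, THF/MeOH, rt
Reagents that add atoms: none
Why: Hydrogenolysis of all ten benzyl ethers, as in the last step of catechin gallate syntheses, where the cyclic benzylic C2–O bonds and the gallate ester survive.

Compound list
1 | acrolein | C=CC=O | starting material
2 | rac-hex-1-en-5-yn-3-ol | C=CC(O)CC#C | intermediate
3 | (2R,3S)-1,2-epoxyhex-5-yn-3-ol | C#CC[C@H](O)[C@H]1CO1 | intermediate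
4 | 3,5-bis(benzyloxy)phenol | Oc1cc(OCc9ccccc9)cc(OCc9ccccc9)c1 | starting material
5 | 1,3-bis(benzyloxy)-5-{[(1R)-1-[(2R)-oxiran-2-yl]but-3-yn-1-yl]oxy}benzene | C#CC[C@@H](Oc1cc(OCc9ccccc9)cc(OCc9ccccc9)c1)[C@H]1CO1 | intermediate
6 | (2R,3R)-5,7-bis(benzyloxy)-2-(prop-2-yn-1-yl)chroman-3-ol | C#CC[C@H]1Oc2cc(OCc9ccccc9)cc(OCc9ccccc9)c2C[C@H]1O | intermediate
7 | (2R,3R)-3,5,7-tris(benzyloxy)-2-(prop-2-yn-1-yl)chromane | C#CC[C@H]1Oc2cc(OCc9ccccc9)cc(OCc9ccccc9)c2C[C@H]1OCc9ccccc9 | intermediate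
8 | 3-bromo-4,5-dihydroxybenzaldehyde | O=Cc1cc(O)c(O)c(Br)c1 | starting material
9 | 3,4-bis(benzyloxy)-5-bromobenzaldehyde | O=Cc1cc(OCc9ccccc9)c(OCc9ccccc9)c(Br)c1 | intermediate
10 | 4,5-bis(benzyloxy)-3-bromo-2-iodobenzaldehyde | O=Cc1cc(OCc9ccccc9)c(OCc9ccccc9)c(Br)c1I | intermediate
11 | rac-1-[4,5-bis(benzyloxy)-3-bromo-2-iodophenyl]prop-2-en-1-ol | C=CC(O)c1cc(OCc9ccccc9)c(OCc9ccccc9)c(Br)c1I | intermediate
12 | (S)-[4,5-bis(benzyloxy)-3-bromo-2-iodophenyl][(2R)-oxiran-2-yl]methanol | O[C@@H](c1cc(OCc9ccccc9)c(OCc9ccccc9)c(Br)c1I)[C@H]1CO1 | intermediate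
13 | 1,3-bis(benzyloxy)-5-{(R)-[4,5-bis(benzyloxy)-3-bromo-2-iodophenyl][(2R)-oxiran-2-yl]methoxy}benzene | c1(O[C@H](c2cc(OCc9ccccc9)c(OCc9ccccc9)c(Br)c2I)[C@H]2CO2)cc(OCc9ccccc9)cc(OCc9ccccc9)c1 | intermediate
14 | (2R,3R)-5,7-bis(benzyloxy)-2-[4,5-bis(benzyloxy)-3-bromo-2-iodophenyl]chroman-3-ol | Ic1c(Br)c(OCc9ccccc9)c(OCc9ccccc9)cc1[C@H]1Oc2cc(OCc9ccccc9)cc(OCc9ccccc9)c2C[C@H]1O | intermediate
15 | 3,4,5-tris(benzyloxy)benzoic acid | OC(=O)c1cc(OCc9ccccc9)c(OCc9ccccc9)c(OCc9ccccc9)c1 | starting material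
16 | (2R,3R)-5,7-bis(benzyloxy)-2-[4,5-bis(benzyloxy)-3-bromo-2-iodophenyl]chroman-3-yl 3,4,5-tris(benzyloxy)benzoate | Ic1c(Br)c(OCc9ccccc9)c(OCc9ccccc9)cc1[C@H]1Oc2cc(OCc9ccccc9)cc(OCc9ccccc9)c2C[C@H]1OC(=O)c1cc(OCc9ccccc9)c(OCc9ccccc9)c(OCc9ccccc9)c1 | intermediate
17 | (2R,3R)-5,7-bis(benzyloxy)-2-{4,5-bis(benzyloxy)-3-bromo-2-[(E)-2-ethoxyethenyl]phenyl}chroman-3-yl 3,4,5-tris(benzyloxy)benzoate | CCO/C=C/c1c(Br)c(OCc9ccccc9)c(OCc9ccccc9)cc1[C@H]1Oc2cc(OCc9ccccc9)cc(OCc9ccccc9)c2C[C@H]1OC(=O)c1cc(OCc9ccccc9)c(OCc9ccccc9)c(OCc9ccccc9)c1 | intermediate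
18 | (2R,3R)-5,7-bis(benzyloxy)-2-[4,5-bis(benzyloxy)-3-bromo-2-(2-ethoxy-2-methoxyethyl)phenyl]chroman-3-yl 3,4,5-tris(benzyloxy)benzoate (acetal carbon as mixture, not isolated) | CCOC(OC)Cc1c(Br)c(OCc9ccccc9)c(OCc9ccccc9)cc1[C@H]1Oc2cc(OCc9ccccc9)cc(OCc9ccccc9)c2C[C@H]1OC(=O)c1cc(OCc9ccccc9)c(OCc9ccccc9)c(OCc9ccccc9)c1 | intermediate
19 | (2R,3R)-5,7-bis(benzyloxy)-2-[4,5-bis(benzyloxy)-3-bromo-2-(2,2-dimethoxyethyl)phenyl]chroman-3-yl 3,4,5-tris(benzyloxy)benzoate | COC(OC)Cc1c(Br)c(OCc9ccccc9)c(OCc9ccccc9)cc1[C@H]1Oc2cc(OCc9ccccc9)cc(OCc9ccccc9)c2C[C@H]1OC(=O)c1cc(OCc9ccccc9)c(OCc9ccccc9)c(OCc9ccccc9)c1 | intermediate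
20 | diarylalkyne: 19 with Br replaced by the 3-[(2R,3R)-3,5,7-tris(benzyloxy)chroman-2-yl]prop-1-yn-1-yl group | COC(OC)Cc1c(C#CC[C@H]2Oc3cc(OCc9ccccc9)cc(OCc9ccccc9)c3C[C@H]2OCc9ccccc9)c(OCc9ccccc9)c(OCc9ccccc9)cc1[C@H]1Oc2cc(OCc9ccccc9)cc(OCc9ccccc9)c2C[C@H]1OC(=O)c1cc(OCc9ccccc9)c(OCc9ccccc9)c(OCc9ccccc9)c1 | intermediate
21 | 1,2-diketone acetal: 20 with the alkyne carbons as C(=O)C(=O) | COC(OC)Cc1c(C(=O)C(=O)C[C@H]2Oc3cc(OCc9ccccc9)cc(OCc9ccccc9)c3C[C@H]2OCc9ccccc9)c(OCc9ccccc9)c(OCc9ccccc9)cc1[C@H]1Oc2cc(OCc9ccccc9)cc(OCc9ccccc9)c2C[C@H]1OC(=O)c1cc(OCc9ccccc9)c(OCc9ccccc9)c(OCc9ccccc9)c1 | intermediate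
22 | acetal enol silane: (Z)-trimethylsilyl enol ether of 21 at C6/C7 | COC(OC)Cc1c([C@H]2Oc3cc(OCc9ccccc9)cc(OCc9ccccc9)c3C[C@H]2OC(=O)c2cc(OCc9ccccc9)c(OCc9ccccc9)c(OCc9ccccc9)c2)cc(OCc9ccccc9)c(OCc9ccccc9)c1C(=O)/C(O[Si](C)(C)C)=C/[C@H]1Oc2cc(OCc9ccccc9)cc(OCc9ccccc9)c2C[C@H]1OCc9ccccc9 | intermediate
23 | 8-methoxy-8,9-dihydro-5H-benzo[7]annulene-5,6(7H)-dione carrying flavan A gallate at C1, benzyloxy at C3 and C4, chroman B at C7 (C7/C8 mixture) | COC1Cc2c([C@H]3Oc4cc(OCc9ccccc9)cc(OCc9ccccc9)c4C[C@H]3OC(=O)c3cc(OCc9ccccc9)c(OCc9ccccc9)c(OCc9ccccc9)c3)cc(OCc9ccccc9)c(OCc9ccccc9)c2C(=O)C(=O)C1[C@H]1Oc2cc(OCc9ccccc9)cc(OCc9ccccc9)c2C[C@H]1OCc9ccccc9 | intermediate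
24 | 5H-benzo[7]annulene-5,6(9H)-dione with C7=C8, substituents as in 23 (not isolated) | O=C1C(=O)C([C@H]2Oc3cc(OCc9ccccc9)cc(OCc9ccccc9)c3C[C@H]2OCc9ccccc9)=CCc2c1c(OCc9ccccc9)c(OCc9ccccc9)cc2[C@H]1Oc2cc(OCc9ccccc9)cc(OCc9ccccc9)c2C[C@H]1OC(=O)c1cc(OCc9ccccc9)c(OCc9ccccc9)c(OCc9ccccc9)c1 | intermediate
25 | perbenzylated benzotropolone (deca-O-benzyl ether of the target, C6–OH free) | O=C(O[C@@H]1Cc2c(OCc9ccccc9)cc(OCc9ccccc9)cc2O[C@@H]1c1cc(OCc9ccccc9)c(OCc9ccccc9)c2c(=O)c(O)c([C@H]3Oc4cc(OCc9ccccc9)cc(OCc9ccccc9)c4C[C@H]3OCc9ccccc9)ccc12)c1cc(OCc9ccccc9)c(OCc9ccccc9)c(OCc9ccccc9)c1 | intermediate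
26 | CNP0217128.1 | O=C(O[C@@H]1Cc2c(O)cc(O)cc2O[C@@H]1c1cc(O)c(O)c2c(=O)c(O)c([C@H]3Oc4cc(O)cc(O)c4C[C@H]3O)ccc12)c1cc(O)c(O)c(O)c1 | target

Total step count: 20. Longest linear sequence: 15 steps (steps 6–20, from 8).

Steps most likely to fail

Step 18. The oxocarbenium ion may be captured by the C5 carbonyl oxygen and lose methanol to an aromatic 2-benzopyrylium ion, or the enol silane may be protodesilylated before the ring closes. The fallback sets out from diketone acetal 21 and drops the silyl enol ether altogether. Aqueous acid (TFA/H2O/CH2Cl2, 0 °C) should unmask the aldehyde to give the keto-aldehyde F1. TsOH in toluene at 50 °C should then bring about an acid-catalysed intramolecular aldol addition of the C7 enol to the aldehyde, giving the 8-hydroxy dione F2. Dehydration through 24 and tautomerisation return the route at 25. Under these reversible conditions O-cyclised species can reopen, while the tropolone is a thermodynamic sink.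

Step 16. The dione may be cleaved further to two acids, the hindered and poorly soluble alkyne may react slowly, or benzylic ethers may be attacked on long exposure. The fallback sets out from alkyne 20 and replaces the direct oxidation by three known operations. Semi-hydrogenation over lead-poisoned Pd/CaCO3 with quinoline should give the Z-alkene F3. OsO4/NMO dihydroxylation should give the syn-diol F4 as a diastereomer mixture. IBX in DMSO should oxidise the diol to the dione without C–C cleavage, returning at 21.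

Step 15. Oxidative addition at the di-ortho-substituted, electron-rich aryl bromide may be too slow, so that copper-mediated homocoupling of alkyne 7 takes over. The fallback sets out from 7 and 19 and uses a preformed alkynylmetal without copper or amine. Deprotonation of 7 with n-BuLi (THF, −78 °C) gives the lithium acetylide F5. ZnCl2 converts it into the alkynylzinc chloride F6. Negishi coupling of F6 with 19 under Pd2(dba)3/XPhos (THF, 60 °C) should return the route at 20.

Further compounds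
F1 | step 18 | keto-aldehyde: 21 with the dimethyl acetal hydrolysed to CH2CHO | O=CCc1c(C(=O)C(=O)C[C@H]2Oc3cc(OCc9ccccc9)cc(OCc9ccccc9)c3C[C@H]2OCc9ccccc9)c(OCc9ccccc9)c(OCc9ccccc9)cc1[C@H]1Oc2cc(OCc9ccccc9)cc(OCc9ccccc9)c2C[C@H]1OC(=O)c1cc(OCc9ccccc9)c(OCc9ccccc9)c(OCc9ccccc9)c1
F2 | step 18 | 8-hydroxy analogue of 23 (aldol, C7/C8 mixture) | OC1Cc2c([C@H]3Oc4cc(OCc9ccccc9)cc(OCc9ccccc9)c4C[C@H]3OC(=O)c3cc(OCc9ccccc9)c(OCc9ccccc9)c(OCc9ccccc9)c3)cc(OCc9ccccc9)c(OCc9ccccc9)c2C(=O)C(=O)C1[C@H]1Oc2cc(OCc9ccccc9)cc(OCc9ccccc9)c2C[C@H]1OCc9ccccc9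
F3 | step 16 | Z-alkene from semi-hydrogenation of 20 | COC(OC)Cc1c(/C=C\C[C@H]2Oc3cc(OCc9ccccc9)cc(OCc9ccccc9)c3C[C@H]2OCc9ccccc9)c(OCc9ccccc9)c(OCc9ccccc9)cc1[C@H]1Oc2cc(OCc9ccccc9)cc(OCc9ccccc9)c2C[C@H]1OC(=O)c1cc(OCc9ccccc9)c(OCc9ccccc9)c(OCc9ccccc9)c1
F4 | step 16 | syn-1,2-diol from F3 (two diastereomers at the carbinol carbons) | COC(OC)Cc1c(C(O)C(O)C[C@H]2Oc3cc(OCc9ccccc9)cc(OCc9ccccc9)c3C[C@H]2OCc9ccccc9)c(OCc9ccccc9)c(OCc9ccccc9)cc1[C@H]1Oc2cc(OCc9ccccc9)cc(OCc9ccccc9)c2C[C@H]1OC(=O)c1cc(OCc9ccccc9)c(OCc9ccccc9)c(OCc9ccccc9)c1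
F5 | step 15 | lithium acetylide of 7 | [Li]C#CC[C@H]1Oc2cc(OCc9ccccc9)cc(OCc9ccccc9)c2C[C@H]1OCc9ccccc9
F6 | step 15 | alkynylzinc chloride of 7 | Cl[Zn]C#CC[C@H]1Oc2cc(OCc9ccccc9)cc(OCc9ccccc9)c2C[C@H]1OCc9ccccc9
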